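The synthesis rests on cutting the two bonds that link C3 and C4 of the γ-butyrolactone (O1, C2 carbonyl, C3, C4, C5) to their benzylic carbons. Trans benzyl arms on neighbouring ring carbons, ring A (3-hydroxy-4-methoxyphenyl) on C3 and ring B (3,4-dimethoxyphenyl) on C4, are the signature of conjugate addition to a 2(5H)-furanone followed by capture of the enolate. In one flask the lithiated ring B dithiane attacks C4 of enantiopure (5R)-5-menthyloxy-2(5H)-furanone and the enolate is benzylated at C3 by the O-benzyl-protected ring A bromide, both stereocentres being dictated by the C5 acetal. Nickel-mediated desulfurisation/debenzylation and reduction of C5 to CH2 then complete the target.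

Key step: step 6

Assumption: W-2 Raney Ni under H2 is taken to cleave the aryl benzyl ether in the same operation as the C–S bonds; the benzyl ether is chosen as phenol protection for that reason, since it also survives the carbanion chemistry of step 6.

Step 1
Reactants: 1 furfural
Product: 2 5-hydroxyfuran-2(5H)-one (racemic hemiacetal)
Conditions: O2, cat. rose bengal (disodium salt, C20H2Cl4I4Na2O5), MeOH, hν (visible), 20 °C
Reagents that add atoms: dioxygen, O=O
Why: Dye-sensitised singlet-oxygen [4+2] cycloaddition to the furan gives an endoperoxide whose methanolysis expels the formyl carbon as methyl formate and leaves the γ-hydroxybutenolide (photooxygenation of furfural), the hemiacetal centre being formed racemic and not yet controlled.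

Step 2
Reactants: 2 5-hydroxyfuran-2(5H)-one; 3 (1R,2S,5R)-menthol
Product: 4 (5R)-5-{[(1R,2S,5R)-2-isopropyl-5-methylcyclohexyl]oxy}furan-2(5H)-one
Conditions: cat. p-TsOH·H2O, toluene, reflux (Dean–Stark); crystallise from petroleum ether, −20 °C; mother liquor re-equilibrated with acid and recrystallised
Reagents that add atoms: none
Why: Acid-catalysed acetalisation (pseudo-ester formation) of the cyclic hemiacetal gives both C5 epimers, which interconvert under acid, and the (5R) diastereomer should be the one that crystallises, so C5 is set by crystallisation-driven epimer selection against the fixed menthyl stereocentres.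

Step 3
Reactants: 5 3,4-dimethoxybenzaldehyde
Product: 6 2-(3,4-dimethoxyphenyl)-1,3-dithiane
Conditions: HS(CH2)3SH, cat. BF3·OEt2, CH2Cl2, 0 °C → rt
Reagents that add atoms: propane-1,3-dithiol, SCCCS
Why: Lewis-acid-catalysed dithioacetalisation of an aromatic aldehyde is a routine condensation and installs the acidic C–H needed for umpolung of the ring B carbonyl carbon.

Step 4
Reactants: 7 3-(benzyloxy)-4-methoxybenzaldehyde
Product: 8 [3-(benzyloxy)-4-methoxyphenyl]methanol
Conditions: NaBH4, MeOH, 0 °C
Reagents that add atoms: none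
Why: Borohydride reduction of an aryl aldehyde to the benzylic alcohol is chemoselective and leaves the benzyl and methyl ethers untouched.

Step 5
Reactants: 8 [3-(benzyloxy)-4-methoxyphenyl]methanol
Product: 9 3-(benzyloxy)-4-methoxybenzyl bromide
Conditions: PBr3, Et2O, 0 °C
Reagents that add atoms: phosphorus tribromide, BrP(Br)Br
Why: Bromination of a primary benzylic alcohol with PBr3 runs through a phosphite ester and SN2 displacement by bromide, is fast at 0 °C on the electron-rich ring, and the aryl benzyl ether should tolerate the brief acid exposure.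

Step 6
Reactants: 6 2-(3,4-dimethoxyphenyl)-1,3-dithiane; 4 (5R)-5-{[(1R,2S,5R)-2-isopropyl-5-methylcyclohexyl]oxy}furan-2(5H)-one; 9 3-(benzyloxy)-4-methoxybenzyl bromide
Product: 12 (3R,4R,5R)-3-[3-(benzyloxy)-4-methoxybenzyl]-4-[2-(3,4-dimethoxyphenyl)-1,3-dithian-2-yl]-5-[(1R,2S,5R)-menthyloxy]dihydrofuran-2(3H)-one, via lithiated dithiane 10 (not isolated), via lithium lactone enolate 11 (not isolated)
Conditions: 6, n-BuLi, THF, −78 → −20 °C; 4, THF, −78 °C; 9, TMEDA, −78 °C → rt; aq. NH4Cl
Reagents that add atoms: none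
Why: n-BuLi removes the C2–H of dithiane 6 to give the sulfur-stabilised benzylic anion 10, which adds as a Michael donor to C4 of butenolide 4, and the lithium enolate 11 so formed is C-alkylated at C3 by bromide 9 in an SN2 step, so that the C4–benzylic and C3–benzylic bonds are both made before work-up. The closest known reaction type is the tandem conjugate addition–enolate alkylation (vicinal difunctionalisation) of 5-alkoxy-2(5H)-furanones with lithiated 2-aryl-1,3-dithianes. No ring is closed, since the lactone is already in place. C4 is controlled by the C5 acetal centre, whose menthyloxy group blocks one face of the flat butenolide so that the anion enters anti to it, and C3 is controlled by C4, whose bulky dithianyl group forces the bromide to the opposite face, which should give the 3,4-trans-4,5-trans (3R,4R,5R) adduct. The step needs 1,4- rather than 1,2-addition, which the soft, charge-delocalised aryl dithiane anion at −78 °C secures, and clean C-monoalkylation, which the reactive benzylic bromide, TMEDA activation of the enolate and the congested tertiary C3 of the product secure.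

Step 7
Reactants: 12 (3R,4R,5R)-3-[3-(benzyloxy)-4-methoxybenzyl]-4-[2-(3,4-dimethoxyphenyl)-1,3-dithian-2-yl]-5-[(1R,2S,5R)-menthyloxy]dihydrofuran-2(3H)-one
Product: 13 (3R,4R,5R)-4-(3,4-dimethoxybenzyl)-3-(3-hydroxy-4-methoxybenzyl)-5-[(1R,2S,5R)-menthyloxy]dihydrofuran-2(3H)-one
Conditions: Raney Ni (W-2, excess, washed neutral), H2 (1 atm), EtOH/THF, reflux
Reagents that add atoms: none
Why: Raney Ni hydrogenolyses both C–S bonds of the benzylic dithioacetal (Mozingo-type desulfurisation) and, under H2, also the aryl benzyl ether, while the lactone acetal, the methyl ethers and the three ring stereocentres, which see neither acid nor base, should remain unchanged.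

Step 8
Reactants: 13 (3R,4R,5R)-4-(3,4-dimethoxybenzyl)-3-(3-hydroxy-4-methoxybenzyl)-5-[(1R,2S,5R)-menthyloxy]dihydrofuran-2(3H)-one
Product: 16 prestegane A, (3R,4R)-4-(3,4-dimethoxybenzyl)-3-(3-hydroxy-4-methoxybenzyl)dihydrofuran-2(3H)-one, via aldehyde carboxylate 14 (not isolated), via hydroxy carboxylate 15 (not isolated)
Conditions: 13 added to NaBH4, KOH, EtOH/H2O, 0 °C → rt; then 2 M HCl, rt
Reagents that add atoms: potassium hydroxide, [K+].[OH-] (its oxygen enters the carboxylate and can remain as the lactone carbonyl oxygen)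
Why: Hydroxide opens the pseudo-ester, the freed hemiacetal loses menthol to give aldehyde 14, borohydride already present reduces it at once to hydroxy carboxylate 15 before C4 can enolise, and acidification closes the γ-lactone by 5-exo-trig acyl substitution with C2 still the carbonyl and C5 now CH2 (saponification, NaBH4 reduction, acid lactonisation), leaving C3 and C4 as set in step 6.

Compound list
1 | furfural (furan-2-carbaldehyde) | O=Cc1ccco1 | starting material
2 | 5-hydroxyfuran-2(5H)-one (racemic hemiacetal) | O=C1C=CC(O)O1 | intermediate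
3 | (1R,2S,5R)-menthol | C[C@@H]1CC[C@H]([C@@H](C1)O)C(C)C | starting material
4 | (5R)-5-{[(1R,2S,5R)-2-isopropyl-5-methylcyclohexyl]oxy}furan-2(5H)-one | O=C1C=C[C@H](O[C@@H]2C[C@H](C)CC[C@H]2C(C)C)O1 | intermediate
5 | 3,4-dimethoxybenzaldehyde | COc1ccc(C=O)cc1OC | starting material
6 | 2-(3,4-dimethoxyphenyl)-1,3-dithiane | COc1ccc(C2SCCCS2)cc1OC | intermediate
7 | 3-(benzyloxy)-4-methoxybenzaldehyde | COc1ccc(C=O)cc1OCc1ccccc1 | starting material
8 | [3-(benzyloxy)-4-methoxyphenyl]methanol | COc1ccc(CO)cc1OCc1ccccc1 | intermediate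
9 | 3-(benzyloxy)-4-methoxybenzyl bromide | COc1ccc(CBr)cc1OCc1ccccc1 | intermediate
10 | 2-(3,4-dimethoxyphenyl)-2-lithio-1,3-dithiane | [Li]C1(c2ccc(OC)c(OC)c2)SCCCS1 | intermediate
11 | lithium (4R,5R)-4-[2-(3,4-dimethoxyphenyl)-1,3-dithian-2-yl]-5-[(1R,2S,5R)-menthyloxy]-4,5-dihydrofuran-2-olate | [Li]OC1=C[C@@H](C2(c3ccc(OC)c(OC)c3)SCCCS2)[C@H](O[C@@H]2C[C@H](C)CC[C@H]2C(C)C)O1 | intermediate
12 | (3R,4R,5R)-3-[3-(benzyloxy)-4-methoxybenzyl]-4-[2-(3,4-dimethoxyphenyl)-1,3-dithian-2-yl]-5-[(1R,2S,5R)-menthyloxy]dihydrofuran-2(3H)-one | COc1ccc(C[C@H]2C(=O)O[C@@H](O[C@@H]3C[C@H](C)CC[C@H]3C(C)C)[C@@H]2C2(c3ccc(OC)c(OC)c3)SCCCS2)cc1OCc1ccccc1 | intermediate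
13 | (3R,4R,5R)-4-(3,4-dimethoxybenzyl)-3-(3-hydroxy-4-methoxybenzyl)-5-[(1R,2S,5R)-menthyloxy]dihydrofuran-2(3H)-one | COc1ccc(C[C@H]2C(=O)O[C@@H](O[C@@H]3C[C@H](C)CC[C@H]3C(C)C)[C@@H]2Cc2ccc(OC)c(OC)c2)cc1O | intermediate
14 | dipotassium (2R,3R)-3-(3,4-dimethoxybenzyl)-2-(4-methoxy-3-oxidobenzyl)-4-oxobutanoate | [K+].[K+].COc1ccc(C[C@@H](C([O-])=O)[C@H](C=O)Cc2ccc(OC)c(OC)c2)cc1[O-] | intermediate
15 | dipotassium (2R,3R)-3-(3,4-dimethoxybenzyl)-4-hydroxy-2-(4-methoxy-3-oxidobenzyl)butanoate | [K+].[K+].COc1ccc(C[C@@H](C([O-])=O)[C@H](CO)Cc2ccc(OC)c(OC)c2)cc1[O-] | intermediate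
16 | prestegane A, (3R,4R)-4-(3,4-dimethoxybenzyl)-3-(3-hydroxy-4-methoxybenzyl)dihydrofuran-2(3H)-one | COc1ccc(C[C@H]2C(=O)OC[C@@H]2Cc2ccc(OC)c(OC)c2)cc1O | target

Total step count: 8
Longest linear sequence: 5 steps (steps 1, 2, 6, 7, 8; the branch through steps 4, 5, 6, 7, 8 is equally long)

Steps most likely to fail

Step 6. The enolate may be quenched by proton transfer before the bromide reacts. The basic carbanion may also deprotonate the butenolide at C5 instead of adding, or the alkylation may lose facial selectivity when run in the same flask. Fallback, setting out from 4 and 6 and returning at 12: the two bond formations are separated. Anion 10 is added to 4 at −78 °C and the enolate is protonated with aq. NH4Cl to give the unalkylated Michael adduct (4R,5R)-4-[2-(3,4-dimethoxyphenyl)-1,3-dithian-2-yl]-5-[(1R,2S,5R)-menthyloxy]dihydrofuran-2(3H)-one F1, which is purified. Its enolate is then regenerated with LiN(SiMe3)2 in THF/DMPU at −78 °C and alkylated with bromide 9, again anti to the C4 substituent, to give 12.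

Step 7. Hydrogenolysis of the benzyl ether may lag behind desulfurisation and leave a mixture of protected and free phenol, or the hot alcoholic nickel slurry may partly solvolyse the lactone acetal. Fallback, setting out from 12 and returning at 16: the two cleavages are decoupled.
- Nickel boride generated from NiCl2·6H2O and NaBH4 in MeOH/THF at 0 °C should remove only the sulfur and give (3R,4R,5R)-3-[3-(benzyloxy)-4-methoxybenzyl]-4-(3,4-dimethoxybenzyl)-5-[(1R,2S,5R)-menthyloxy]dihydrofuran-2(3H)-one F2.
- The NaBH4/KOH reduction and acid lactonisation of step 8 then give (3R,4R)-3-[3-(benzyloxy)-4-methoxybenzyl]-4-(3,4-dimethoxybenzyl)dihydrofuran-2(3H)-one F3.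
- Hydrogenolysis over 10% Pd/C (H2, EtOAc/EtOH, rt) on this sulfur-free lactone should deliver 16, and it also converges any partly debenzylated material.

Step 8. The open-chain aldehyde may enolise at C4 in the alkaline medium before it is reduced, which would erode the trans relationship. Fallback, setting out from 13 and returning at 16: the auxiliary is removed under acid instead of base. Hydrolysis of the menthyl acetal (2 M HCl, dioxane, 50 °C) gives the pseudo-acid (3R,4R)-4-(3,4-dimethoxybenzyl)-5-hydroxy-3-(3-hydroxy-4-methoxybenzyl)dihydrofuran-2(3H)-one F4 as a mixture of C5 anomers. Its masked aldehyde is reduced by NaBH4 in cold, NaHCO3-buffered aqueous EtOH, where enolisation is slow, and acidification relactonises to 16.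

Further compounds
F1 | step 6 | (4R,5R)-4-[2-(3,4-dimethoxyphenyl)-1,3-dithian-2-yl]-5-[(1R,2S,5R)-menthyloxy]dihydrofuran-2(3H)-one | O=C1C[C@@H](C2(c3ccc(OC)c(OC)c3)SCCCS2)[C@H](O[C@@H]2C[C@H](C)CC[C@H]2C(C)C)O1
F2 | step 7 | (3R,4R,5R)-3-[3-(benzyloxy)-4-methoxybenzyl]-4-(3,4-dimethoxybenzyl)-5-[(1R,2S,5R)-menthyloxy]dihydrofuran-2(3H)-one | COc1ccc(C[C@H]2C(=O)O[C@@H](O[C@@H]3C[C@H](C)CC[C@H]3C(C)C)[C@@H]2Cc2ccc(OC)c(OC)c2)cc1OCc1ccccc1
F3 | step 7 | (3R,4R)-3-[3-(benzyloxy)-4-methoxybenzyl]-4-(3,4-dimethoxybenzyl)dihydrofuran-2(3H)-one | COc1ccc(C[C@H]2C(=O)OC[C@@H]2Cc2ccc(OC)c(OC)c2)cc1OCc1ccccc1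
F4 | step 8 | (3R,4R)-4-(3,4-dimethoxybenzyl)-5-hydroxy-3-(3-hydroxy-4-methoxybenzyl)dihydrofuran-2(3H)-one (C5 anomers) | COc1ccc(C[C@H]2C(=O)OC(O)[C@@H]2Cc2ccc(OC)c(OC)c2)cc1O
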